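**Retrosynthetic overview**

- The plan rests on C3 and C4 of ring C. They bridge the C2 carbinol carbon (the only stereocentre, bonded to O1 and ring B) and C4a of ring A. At the ketone oxidation level this bridge is the C3=C4 double bond of a 4-silyloxy-2H-chromene.
- Ring C is cut at C3=C4 by ring-closing metathesis between the vinyl group on C2 and a 1-silyloxyvinyl group on ring A. Acid then unmasks C4=O and both phenols.
- O1–C2 and the (S) centre come from an iridium-catalysed, branched-selective allylic etherification of a ring A 2'-hydroxyacetophenone aryloxide with a ring B cinnamyl carbonate. The acetyl group then becomes the silyl enol ether.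
- Ring A partner: 2',6'-dihydroxy-4'-methoxyacetophenone, mono-MOM ether, O-allyl ether, Claisen rearrangement to the one free ortho carbon (future C8), cross-metathesis of allyl to prenyl. Ring B partner: isovanillin, MOM ether, Wittig, reduction, tert-butyl carbonate.
- Rings A and B are bought; ring C is the only ring built, and it is built last.

Key step: step 11

Assumption: with aryl-substituted allyl electrophiles the (Sa,Sc,Sc)-phosphoramidite–iridium catalyst is taken to deliver oxygen nucleophiles to the face that gives the (S)-ether, as is usual for this ligand class; the mirror-image ligand would be used if the first sample of the ether showed the opposite sense.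

**Route**

Step 1
Reactants: 1 2',6'-dihydroxy-4'-methoxyacetophenone
Product: 2 1-[2-hydroxy-4-methoxy-6-(methoxymethoxy)phenyl]ethan-1-one
Conditions: MOMCl (1.1 equiv), i-Pr2NEt, CH2Cl2, 0 °C → rt
Reagents that add atoms: chloromethyl methyl ether (MOMCl), COCCl
Why: O-alkylation of a phenol with an α-chloro ether (MOM protection); the two hydroxyls of 1 are equivalent, and once one is etherified the other is held in a hydrogen bond to the acetyl carbonyl and reacts far more slowly, so a single mono-ether is expected.

Step 2
Reactants: 2 1-[2-hydroxy-4-methoxy-6-(methoxymethoxy)phenyl]ethan-1-one; 3 allyl bromide (3-bromoprop-1-ene)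
Product: 4 1-[4-methoxy-2-(methoxymethoxy)-6-(prop-2-en-1-yloxy)phenyl]ethan-1-one
Conditions: K2CO3, DMF, 60 °C
Reagents that add atoms: none
Why: Williamson ether synthesis in which carbonate in DMF deprotonates the chelated phenol and the primary allylic bromide is taken at oxygen, the MOM ether and the ketone being inert.

Step 3
Reactants: 4 1-[4-methoxy-2-(methoxymethoxy)-6-(prop-2-en-1-yloxy)phenyl]ethan-1-one
Product: 6 1-[2-hydroxy-4-methoxy-6-(methoxymethoxy)-3-(prop-2-en-1-yl)phenyl]ethan-1-one, via ortho-dienone 5 (not isolated)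
Conditions: PhNEt2, 200 °C, Ar
Reagents that add atoms: none
Why: Aromatic Claisen rearrangement in which the [3,3] shift can deliver the allyl group only to the one unsubstituted ortho carbon (the future C8), after which dienone 5 tautomerises to the chelated phenol; the MOM ether tolerates neutral heating in the amine solvent.

Step 4
Reactants: 6 1-[2-hydroxy-4-methoxy-6-(methoxymethoxy)-3-(prop-2-en-1-yl)phenyl]ethan-1-one; 7 2-methyl-2-butene
Product: 8 1-[2-hydroxy-4-methoxy-6-(methoxymethoxy)-3-(3-methylbut-2-en-1-yl)phenyl]ethan-1-one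
Conditions: second-generation Grubbs catalyst (H2IMes)(PCy3)Cl2Ru=CHPh (3 mol %), 2-methyl-2-butene (large excess), CH2Cl2, 40 °C, sealed
Reagents that add atoms: none
Why: Olefin cross-metathesis in which the terminal allyl alkene exchanges its CH2 end for the isopropylidene end of the excess 2-methyl-2-butene with loss of propene, the trisubstituted prenyl alkene being the unreactive end point; the free phenol, the ketone and the MOM ether are tolerated by the ruthenium alkylidene.

Step 5
Reactants: 9 isovanillin (3-hydroxy-4-methoxybenzaldehyde)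
Product: 10 4-methoxy-3-(methoxymethoxy)benzaldehyde
Conditions: MOMCl, i-Pr2NEt, CH2Cl2, 0 °C → rt
Reagents that add atoms: chloromethyl methyl ether (MOMCl), COCCl
Why: MOM protection of the only phenol by O-alkylation, which gives a group stable to ylide, hydride, base and both metal catalysts and removable by acid at the end.

Step 6
Reactants: 10 4-methoxy-3-(methoxymethoxy)benzaldehyde; 11 ethyl (triphenylphosphoranylidene)acetate
Product: 12 ethyl (2E)-3-[4-methoxy-3-(methoxymethoxy)phenyl]prop-2-enoate
Conditions: toluene, 80 °C
Reagents that add atoms: none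
Why: Wittig olefination with a stabilised ylide, which with an aromatic aldehyde is expected to give the (E)-cinnamate.

Step 7
Reactants: 12 ethyl (2E)-3-[4-methoxy-3-(methoxymethoxy)phenyl]prop-2-enoate
Product: 13 (2E)-3-[4-methoxy-3-(methoxymethoxy)phenyl]prop-2-en-1-ol
Conditions: i-Bu2AlH (2.2 equiv), CH2Cl2, −78 → 0 °C; aq. potassium sodium tartrate
Reagents that add atoms: none
Why: 1,2-Reduction of the conjugated ester to the allylic alcohol by the aluminium hydride at low temperature, which leaves the alkene geometry and the MOM ether untouched.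

Step 8
Reactants: 13 (2E)-3-[4-methoxy-3-(methoxymethoxy)phenyl]prop-2-en-1-ol
Product: 14 tert-butyl (2E)-3-[4-methoxy-3-(methoxymethoxy)phenyl]prop-2-en-1-yl carbonate
Conditions: Boc2O, n-Bu4NHSO4 (cat.), 30% aq. NaOH, CH2Cl2, 0 °C → rt
Reagents that add atoms: di-tert-butyl dicarbonate (Boc2O), CC(C)(C)OC(=O)OC(=O)OC(C)(C)C
Why: Acylation of the primary allylic alcohol to the mixed carbonate under phase-transfer conditions; the tert-butyl carbonate is chosen because the tert-butoxide it releases in step 9 is too hindered to compete with the aryloxide as a nucleophile.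

Step 9
Reactants: 8 1-[2-hydroxy-4-methoxy-6-(methoxymethoxy)-3-(3-methylbut-2-en-1-yl)phenyl]ethan-1-one; 14 tert-butyl (2E)-3-[4-methoxy-3-(methoxymethoxy)phenyl]prop-2-en-1-yl carbonate
Product: 16 1-[2-{[(1S)-1-[4-methoxy-3-(methoxymethoxy)phenyl]prop-2-en-1-yl]oxy}-4-methoxy-6-(methoxymethoxy)-3-(3-methylbut-2-en-1-yl)phenyl]ethan-1-one, via sodium aryloxide 15 (not isolated)
Conditions: NaH (1.0 equiv), THF, 0 °C; then 14 (1.3 equiv), [Ir(cod)Cl]2 (2 mol %), (Sa,Sc,Sc)-O,O'-(1,1'-binaphthalene-2,2'-diyl) N,N-bis(1-phenylethyl)phosphoramidite (4 mol %, pre-activated with n-PrNH2), THF, rt → 35 °C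
Reagents that add atoms: none
Why: Iridium-catalysed asymmetric allylic etherification of an alkali aryloxide, in which the cyclometalated iridium–phosphoramidite complex ionises 14 to an allyliridium intermediate that the aryloxide attacks at the aryl-substituted terminus to give the branched ether, the (Sa,Sc,Sc) ligand fixing the face of attack so that C2 is formed as (S); the reaction is stopped at full conversion of 15 so that the product is not re-ionised.

Step 10
Reactants: 16 1-[2-{[(1S)-1-[4-methoxy-3-(methoxymethoxy)phenyl]prop-2-en-1-yl]oxy}-4-methoxy-6-(methoxymethoxy)-3-(3-methylbut-2-en-1-yl)phenyl]ethan-1-one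
Product: 18 tert-butyl({1-[2-{[(1S)-1-[4-methoxy-3-(methoxymethoxy)phenyl]prop-2-en-1-yl]oxy}-4-methoxy-6-(methoxymethoxy)-3-(3-methylbut-2-en-1-yl)phenyl]ethenyl}oxy)dimethylsilane, via potassium enolate 17 (not isolated)
Conditions: KN(SiMe3)2 (1.15 equiv), THF, −78 °C; then TBSCl, −78 → 0 °C
Reagents that add atoms: tert-butyldimethylsilyl chloride (TBSCl), CC(C)(C)[Si](C)(C)Cl
Why: Silyl enol ether formation by kinetic deprotonation of the methyl ketone, the only readily enolisable position, and O-silylation of the potassium enolate; the base-only conditions leave the MOM ethers and the ionisable allylic aryl ether intact, and the C2–H is far less acidic than the ketone methyl, so the stereocentre is not touched.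

Step 11
Reactants: 18 tert-butyl({1-[2-{[(1S)-1-[4-methoxy-3-(methoxymethoxy)phenyl]prop-2-en-1-yl]oxy}-4-methoxy-6-(methoxymethoxy)-3-(3-methylbut-2-en-1-yl)phenyl]ethenyl}oxy)dimethylsilane
Product: 19 tert-butyl{[(2S)-7-methoxy-2-[4-methoxy-3-(methoxymethoxy)phenyl]-5-(methoxymethoxy)-8-(3-methylbut-2-en-1-yl)-2H-chromen-4-yl]oxy}dimethylsilane
Conditions: second-generation Grubbs catalyst (H2IMes)(PCy3)Cl2Ru=CHPh (10 mol %, two portions), 1,4-benzoquinone (20 mol %), degassed benzene (0.005 M), 50 °C, Ar sparge, dark
Reagents that add atoms: none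
Why: Ring-closing olefin metathesis of an olefinic silyl enol ether, a known way to cyclic silyl enol ethers with ruthenium alkylidenes: the catalyst exchanges onto the monosubstituted vinyl group at C2, the new alkylidene adds [2+2] across the 1,1-disubstituted enol ether with ruthenium on the CH2 carbon, and cycloreversion forms C3=C4 and gives Ru=CH2, the chain carrier, the two lost CH2 groups leaving as ethene. Ring C closes as a six-membered ring with both carbons of the new double bond in the ring, and the product is an aryl-conjugated enol ether. No stereocentre is created; C2 is a spectator whose C–H and C–O bonds are not involved, so the (S) configuration from step 9 is carried through, and because C4 stays masked no base ever meets the free flavanone. The selectivity needed is closure onto the enol ether in preference to the trisubstituted prenyl alkene on C8, which would give a seven-membered oxepine with loss of isobutene; the smaller ring, the conjugation gained and the sluggishness of the trisubstituted alkene should favour ring C, and high dilution suppresses dimerisation through the vinyl group. Benzoquinone is added to intercept ruthenium hydrides that would move the new double bond toward C2, and the moderate temperature and exclusion of light guard the 2H-chromene against electrocyclic ring opening.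

Step 12
Reactants: 19 tert-butyl{[(2S)-7-methoxy-2-[4-methoxy-3-(methoxymethoxy)phenyl]-5-(methoxymethoxy)-8-(3-methylbut-2-en-1-yl)-2H-chromen-4-yl]oxy}dimethylsilane
Product: 21 (2S)-5-hydroxy-2-(3-hydroxy-4-methoxyphenyl)-7-methoxy-8-(3-methylbut-2-en-1-yl)-2,3-dihydro-4H-chromen-4-one, via bis-MOM flavanone 20 (not isolated)
Conditions: 3 M aq. HCl, THF, 40 °C
Reagents that add atoms: none
Why: Acid hydrolysis of the silyl enol ether (protonation at C3, loss of silanol) followed by acetal hydrolysis of both MOM ethers; the prenyl group has no free ortho hydroxyl with which to cyclise (its neighbours are O1 and the 7-methoxy group), and the flavanone is opened by base, not by mild acid, so C2 should keep its configuration.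

**Compound list**

1 | 2',6'-dihydroxy-4'-methoxyacetophenone | CC(=O)c1c(O)cc(OC)cc1O | starting material
2 | 1-[2-hydroxy-4-methoxy-6-(methoxymethoxy)phenyl]ethan-1-one | CC(=O)c1c(O)cc(OC)cc1OCOC | intermediate
3 | allyl bromide (3-bromoprop-1-ene) | C=CCBr | starting material
4 | 1-[4-methoxy-2-(methoxymethoxy)-6-(prop-2-en-1-yloxy)phenyl]ethan-1-one | CC(=O)c1c(OCC=C)cc(OC)cc1OCOC | intermediate
5 | 2-acetyl-5-methoxy-3-(methoxymethoxy)-6-(prop-2-en-1-yl)cyclohexa-2,4-dien-1-one (ortho-dienone, not isolated) | CC(=O)C1=C(OCOC)C=C(OC)C(CC=C)C1=O | intermediate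
6 | 1-[2-hydroxy-4-methoxy-6-(methoxymethoxy)-3-(prop-2-en-1-yl)phenyl]ethan-1-one | CC(=O)c1c(O)c(CC=C)c(OC)cc1OCOC | intermediate
7 | 2-methyl-2-butene | CC=C(C)C | starting material
8 | 1-[2-hydroxy-4-methoxy-6-(methoxymethoxy)-3-(3-methylbut-2-en-1-yl)phenyl]ethan-1-one | CC(=O)c1c(O)c(CC=C(C)C)c(OC)cc1OCOC | intermediate
9 | isovanillin (3-hydroxy-4-methoxybenzaldehyde) | COc1ccc(C=O)cc1O | starting material
10 | 4-methoxy-3-(methoxymethoxy)benzaldehyde | COCOc1cc(C=O)ccc1OC | intermediate
11 | ethyl (triphenylphosphoranylidene)acetate | CCOC(=O)C=P(c1ccccc1)(c1ccccc1)c1ccccc1 | starting material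
12 | ethyl (2E)-3-[4-methoxy-3-(methoxymethoxy)phenyl]prop-2-enoate | CCOC(=O)/C=C/c1ccc(OC)c(OCOC)c1 | intermediate
13 | (2E)-3-[4-methoxy-3-(methoxymethoxy)phenyl]prop-2-en-1-ol | OC/C=C/c1ccc(OC)c(OCOC)c1 | intermediate
14 | tert-butyl (2E)-3-[4-methoxy-3-(methoxymethoxy)phenyl]prop-2-en-1-yl carbonate | CC(C)(C)OC(=O)OC/C=C/c1ccc(OC)c(OCOC)c1 | intermediate
15 | sodium 2-acetyl-5-methoxy-3-(methoxymethoxy)-6-(3-methylbut-2-en-1-yl)phenolate (not isolated) | CC(=O)c1c([O-])c(CC=C(C)C)c(OC)cc1OCOC.[Na+] | intermediate
16 | 1-[2-{[(1S)-1-[4-methoxy-3-(methoxymethoxy)phenyl]prop-2-en-1-yl]oxy}-4-methoxy-6-(methoxymethoxy)-3-(3-methylbut-2-en-1-yl)phenyl]ethan-1-one | COc1ccc([C@H](C=C)Oc2c(C(C)=O)c(OCOC)cc(OC)c2CC=C(C)C)cc1OCOC | intermediate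
17 | potassium enolate of 16 (not isolated) | COc1ccc([C@H](C=C)Oc2c(C(=C)[O-])c(OCOC)cc(OC)c2CC=C(C)C)cc1OCOC.[K+] | intermediate
18 | tert-butyl({1-[2-{[(1S)-1-[4-methoxy-3-(methoxymethoxy)phenyl]prop-2-en-1-yl]oxy}-4-methoxy-6-(methoxymethoxy)-3-(3-methylbut-2-en-1-yl)phenyl]ethenyl}oxy)dimethylsilane | COc1ccc([C@H](C=C)Oc2c(C(=C)O[Si](C)(C)C(C)(C)C)c(OCOC)cc(OC)c2CC=C(C)C)cc1OCOC | intermediate
19 | tert-butyl{[(2S)-7-methoxy-2-[4-methoxy-3-(methoxymethoxy)phenyl]-5-(methoxymethoxy)-8-(3-methylbut-2-en-1-yl)-2H-chromen-4-yl]oxy}dimethylsilane | COc1ccc([C@@H]2C=C(O[Si](C)(C)C(C)(C)C)c3c(OCOC)cc(OC)c(CC=C(C)C)c3O2)cc1OCOC | intermediate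
20 | (2S)-7-methoxy-2-[4-methoxy-3-(methoxymethoxy)phenyl]-5-(methoxymethoxy)-8-(3-methylbut-2-en-1-yl)-2,3-dihydro-4H-chromen-4-one (not isolated) | COc1ccc([C@@H]2CC(=O)c3c(OCOC)cc(OC)c(CC=C(C)C)c3O2)cc1OCOC | intermediate
21 | (2S)-5-hydroxy-2-(3-hydroxy-4-methoxyphenyl)-7-methoxy-8-(3-methylbut-2-en-1-yl)-2,3-dihydro-4H-chromen-4-one | COc1ccc([C@@H]2CC(=O)c3c(O)cc(OC)c(CC=C(C)C)c3O2)cc1O | target

**Step count and risks**

Total step count: 12. Longest linear sequence: 8 steps (steps 1–4 or 5–8, then 9–12).

Steps most likely to fail: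

1. Step 11 (ring-closing metathesis). What may go wrong:
   - The C2-bound alkylidene may close onto the prenyl alkene and give the seven-membered ring with loss of isobutene.
   - The catalyst may stall at the hindered, electron-rich enol ether.
   - Ruthenium hydrides may shift the new double bond.
   - Electrocyclic opening of the 2H-chromene may erode C2.

   Fallback: ring C is closed at O1–C2 by oxa-Michael addition instead of at C3=C4. It sets out from 8 and 10. Claisen–Schmidt condensation (KOH, EtOH, rt) should give (2E)-1-[2-hydroxy-4-methoxy-6-(methoxymethoxy)-3-(3-methylbut-2-en-1-yl)phenyl]-3-[4-methoxy-3-(methoxymethoxy)phenyl]prop-2-en-1-one F1. Heating with NaOAc in EtOH should close the only free phenol onto the enone to give racemic 7-methoxy-2-[4-methoxy-3-(methoxymethoxy)phenyl]-5-(methoxymethoxy)-8-(3-methylbut-2-en-1-yl)-2,3-dihydro-4H-chromen-4-one F2. Preparative HPLC on a chiral stationary phase should separate the (S)-enantiomer from the (R)-enantiomer of the bis-MOM flavanone F3, which can be returned to the racemate with base. The route is rejoined at 20, which is deprotected with the acid of step 12.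

2. Step 9 (iridium-catalysed etherification). What may go wrong:
   - The hindered, chelated aryloxide may attack slowly.
   - The catalyst may re-ionise the branched ether, since the ortho-acyl aryloxide is a good leaving group and the para-methoxyaryl group stabilises the allyl cation; this would erode the enantiomeric purity and cause drift to the linear cinnamyl ether.
   - The aryloxide may be alkylated at carbon.

   Fallback: the stereocentre is taken from a resolved alcohol and transferred by a stereospecific rhodium-catalysed etherification. It sets out from 10 and 8. Addition of CH2=CHMgBr (THF, 0 °C) to 10 should give racemic 1-[4-methoxy-3-(methoxymethoxy)phenyl]prop-2-en-1-ol F4. Kinetic resolution with immobilised Candida antarctica lipase B and vinyl acetate should leave (1S)-1-[4-methoxy-3-(methoxymethoxy)phenyl]prop-2-en-1-ol F5 and acylate the other enantiomer to (1R)-1-[4-methoxy-3-(methoxymethoxy)phenyl]prop-2-en-1-yl acetate F6, which is separated. ClCO2Me and pyridine (CH2Cl2, 0 °C) should convert F5 to methyl (1S)-1-[4-methoxy-3-(methoxymethoxy)phenyl]prop-2-en-1-yl carbonate F7, used at once. The enantiospecific allylic etherification of sodium aryloxide 15 (from 8 and NaH) with F7 under RhCl(PPh3)3 and P(OMe)3 (THF, 0 °C → rt) is a known reaction for ortho-disubstituted phenols. It should go with net retention at the substituted carbon and give 16, where the route is rejoined.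

3. Step 12 (acid unmasking). What may go wrong:
   - Acid-promoted ionisation or ring opening at the para-methoxyaryl-substituted C2 may cause partial loss of configuration.
   - The non-chelated ring B MOM ether may cleave slowly, forcing conditions under which water or HCl adds to the prenyl alkene.

   Fallback: a two-stage end game without protic hydrolysis. It sets out from 19. Fluoride attack at silicon (Bu4NF buffered with AcOH, THF, −20 °C) should release the ketone and give 20, now isolated. Thiol transacetalisation under a mild Lewis acid (ZnBr2, n-PrSH, CH2Cl2, 0 °C, short contact) should then remove both MOM ethers and give 21, where the route is rejoined. No new compound is made.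

**Further compounds**

F1 | step 11 | (2E)-1-[2-hydroxy-4-methoxy-6-(methoxymethoxy)-3-(3-methylbut-2-en-1-yl)phenyl]-3-[4-methoxy-3-(methoxymethoxy)phenyl]prop-2-en-1-one | COCOc1cc(/C=C/C(=O)c2c(O)c(CC=C(C)C)c(OC)cc2OCOC)ccc1OC
F2 | step 11 | racemic 7-methoxy-2-[4-methoxy-3-(methoxymethoxy)phenyl]-5-(methoxymethoxy)-8-(3-methylbut-2-en-1-yl)-2,3-dihydro-4H-chromen-4-one | COc1ccc(C2CC(=O)c3c(OCOC)cc(OC)c(CC=C(C)C)c3O2)cc1OCOC
F3 | step 11 | (2R)-7-methoxy-2-[4-methoxy-3-(methoxymethoxy)phenyl]-5-(methoxymethoxy)-8-(3-methylbut-2-en-1-yl)-2,3-dihydro-4H-chromen-4-one | COc1ccc([C@H]2CC(=O)c3c(OCOC)cc(OC)c(CC=C(C)C)c3O2)cc1OCOC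
F4 | step 9 | racemic 1-[4-methoxy-3-(methoxymethoxy)phenyl]prop-2-en-1-ol | C=CC(O)c1ccc(OC)c(OCOC)c1
F5 | step 9 | (1S)-1-[4-methoxy-3-(methoxymethoxy)phenyl]prop-2-en-1-ol | C=C[C@H](O)c1ccc(OC)c(OCOC)c1
F6 | step 9 | (1R)-1-[4-methoxy-3-(methoxymethoxy)phenyl]prop-2-en-1-yl acetate | C=C[C@@H](OC(C)=O)c1ccc(OC)c(OCOC)c1
F7 | step 9 | methyl (1S)-1-[4-methoxy-3-(methoxymethoxy)phenyl]prop-2-en-1-yl carbonate | C=C[C@H](OC(=O)OC)c1ccc(OC)c(OCOC)c1
F0 | step 12 | none | none
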